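Set two amounts side by side for each flask: the starting material charged, and the target its catalyst can make before it stops working.

| flask | starting material | free catalyst | time |
|---|---|---|---|
| zeta | 200 mM | 2.00 mM |  |
| alpha | 400 mM | 2.00 mM |  |
| theta | 200 mM | 3.00 mM |  |
| delta | 200 mM | 2.00 mM | 72 min |

| run | time / min | [starting material] / mM |
|---|---|---|
| zeta run | 0.48 | 151.4 |
| zeta run | 1.1 | 118.4 |
| zeta run | 2.4 | 88.4 |
| zeta run | 5.4 | 61.2 |
| zeta run | 12 | 42.2 |
| alpha run | 0.48 | 323.7 |
| alpha run | 1.1 | 282.0 |
| alpha run | 2.4 | 248.8 |
| alpha run | 5.4 | 221.1 |
| alpha run | 12 | 217.1 |
| theta run | 0.48 | 134.4 |
| theta run | 1.1 | 91.7 |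
| theta run | 2.4 | 57.4 |
| theta run | 5.4 | 28.3 |
| theta run | 12 | 11.7 |

(each reading ± 2 mM)

- Overall: starting material -> target, with free catalyst as catalyst.
- Constant volume, constant temperature.
- Bound and free are read together.
- An order is taken over about fifteen percent of the charge, up and down.

- the exponent of [starting material] in the starting rate at the charge of the zeta run (at the point where two percent of the starting material have become target) (one fixed amount of target, the same in the runs compared)
- the exponent of [free catalyst] in the starting rate at the charge of the zeta run (at the point where two percent of the starting material have become target)
- starting material in the delta run at 72 min, as a share of the starting material charged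

The second amount shows in alpha. From 5.4 min to 12 min, alpha loses 4.00 mM of starting material although 217.1 mM is still there. I doubt that target explains this. Over the same interval theta, which reaches 188 mM of target by its last reading against alpha's 183 mM, loses more, 16.6 mM, but theta was also charged with more catalyst.

So I read alpha as a flask whose catalyst has stopped, and I divide: 91.5 of target per free catalyst charged, the capacity or turnover number. I assume that target made and catalyst lost keep one ratio as a flask empties. Then a flask can make its capacity times its catalyst. Delta can make 183 mM from a charge of 200 mM, so in delta I expect the catalyst to stop first, with 8.55% of the starting material remaining.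

The forecast gives orders of 0.8 and 1 and a share of 9.5%, a little above mine, on the ground that “capacity is about 183 mM for 2 mM”.

The flask gives 0.80, 1.0 and 8.92%.

    free catalyst + starting material ⇌ catalyst-substrate complex (660.0 L mol⁻¹ min⁻¹, 61.80 min⁻¹)
    catalyst-substrate complex → target + free catalyst (377.4 min⁻¹)
    free catalyst + starting material → spent catalyst + starting material (6.180 L mol⁻¹ min⁻¹)
    free catalyst + target ⇌ catalyst-product complex, settled at all times (11.40 L mol⁻¹)

Delta has made 182 mM of target, 91.1 per catalyst charged, against the capacity of 91.5 read from alpha. Capacity times catalyst gives theta 274 mM for its 200 mM charge, and the reading at 12 min already stands past delta's amount. The reason for delta's remainder is the passing of free catalyst into spent catalyst: delta keeps 8.92% of its starting material at 72 min with that step and 0% without it.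

All runs stem from a simulated flask on assumed constants.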